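**Strategy.** Ring A is cut at C1–C10 and C3–C4 (labdane numbering). This exposes the 1,3-relationship, across the C1–C2–C3 bridge, of the two fully substituted carbons: C4, a latent malonate carbon, and methyl-bearing C10, alpha to a temporary C9 carbonyl in ring B. The key step joins both nucleophilic sites of a ring B dianion (C10 enolate and C4 malonate, C8 blocked as an enaminone) to 1-chloro-3-iodopropane in one flask. It closes ring A, creates both quaternary carbons and fixes the trans ring fusion from C5. The blocking carbon becomes the C8 formyl group; C9 is then vinylated, extended to the butenolide and reduced by allylic transposition.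

Key step: step 3

Remark on numbering: C10 carries the angular methyl, C5 is the ring-fusion CH, C4 carries the two CH2OH groups, C9 the side chain, C8 the formyl group (C17); ring A = C1–C5 and C10, ring B = C5–C10.

Assumption: the (S)-BINOL-derived aluminate is taken to give the (1S) adduct 3, by analogy with the sense recalled for cyclohex-2-en-1-one; if the sense is opposite, the (R)-catalyst is used.

Compounds 1, 2, 5, 9 and 12 are taken as commercially available.

**Step 1**
Reactants: 1 2-methylcyclohex-2-en-1-one; 2 dimethyl malonate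
Product: 3 dimethyl 2-[(1S)-2-methyl-3-oxocyclohexyl]propanedioate (both C-2 epimers)
Conditions: LiAl[(S)-BINOLate]2 (10 mol %), KOtBu (9 mol %), 4 Å molecular sieves, THF, rt
Reagents that add atoms: none
Why: Heterobimetallic (Lewis acid/Brønsted base) asymmetric Michael addition of the kind established for cyclic enones; the chiral aluminate fixes the face of attack at C5 (S), and the epimer mixture at C10 is irrelevant because C10 becomes an enolate in step 3.

**Step 2**
Reactants: 3 dimethyl 2-[(1S)-2-methyl-3-oxocyclohexyl]propanedioate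
Product: 4 dimethyl 2-[(1S,4E)-4-[(dimethylamino)methylidene]-2-methyl-3-oxocyclohexyl]propanedioate (both C-2 epimers)
Conditions: t-BuOCH(NMe2)2 (1.5 equiv), toluene, 80 °C
Reagents that add atoms: tert-butoxybis(dimethylamino)methane (Bredereck's reagent), CN(C)C(OC(C)(C)C)N(C)C
Why: Aminomethylenation of the only alpha-methylene (C8) gives the E enaminone, which blocks C8 against enolisation and installs C17, the future formyl carbon, while C5 is untouched.

**Step 3**
Reactants: 4 dimethyl 2-[(1S,4E)-4-[(dimethylamino)methylidene]-2-methyl-3-oxocyclohexyl]propanedioate; 5 1-chloro-3-iodopropane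
Product: 7 dimethyl (4aR,6E,8aS)-6-[(dimethylamino)methylidene]-4a-methyl-5-oxooctahydronaphthalene-1,1(2H)-dicarboxylate (trans-fused), via chloropropyl ketone 6 (not isolated)
Conditions: LiN(i-Pr)2 (2.3 equiv), THF–DMPU, −78 → −20 °C; 5 (1.05 equiv), −78 → 0 °C; then NaI (10 mol %), 55 °C
Reagents that add atoms: none
Why: Two equivalents of LiN(i-Pr)2 remove first the malonate proton and then the only remaining enolisable proton, the C10 methine alpha-prime to the vinylogous-amide carbonyl, giving a C4/C10 dianion; the far more basic cross-conjugated enolate attacks the iodide terminus of 5 by SN2 (C1–C10) to give 6, whose lithium malonate displaces chloride on warming (C3–C4). The closest known reaction types are the alkylation of ketone and beta-keto ester dianions at their more basic carbon and the angular alkylation of alpha-blocked 2-methylcyclohexanones, combined here with malonate ring closure onto an omega-halide. Ring A is closed by a 6-exo-tet displacement at C3 with the malonate carbon C4 as nucleophile; no bond of ring B is formed. The new stereocentre C10 is controlled by C5: allylic 1,2-strain with the C10 methyl pushes the bulky C5 substituent pseudoaxial, so the electrophile enters axially on the opposite face, which places C1 trans to C4 and the methyl anti to H5 (trans ring fusion); C4 becomes quaternary but is not stereogenic. The step needs chemoselectivity (enolate before malonate), which the difference in basicity and the iodide/chloride differentiation of 5 should secure, and regioselective enolisation, which the C8 blocking group secures; malonate alkylation first would lead, through intramolecular enolate alkylation, to the cis-fused isomer.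

**Step 4**
Reactants: 7 dimethyl (4aR,6E,8aS)-6-[(dimethylamino)methylidene]-4a-methyl-5-oxooctahydronaphthalene-1,1(2H)-dicarboxylate
Product: 8 dimethyl (4aR,8aR)-5-chloro-6-formyl-4a-methyl-3,4,4a,7,8,8a-hexahydronaphthalene-1,1(2H)-dicarboxylate
Conditions: POCl3 (1.2 equiv), CH2Cl2, 0 °C → rt; then H2O, 0 °C
Reagents that add atoms: phosphoryl chloride, O=P(Cl)(Cl)Cl; water, O
Why: Arnold–Vilsmeier-type activation (O-phosphorylation of the vinylogous amide, chloride addition–elimination at C9, hydrolysis of the chlorovinyl iminium salt) turns the blocking group into the beta-chloro enal, so that C17 is at the aldehyde level and C9 carries a leaving group.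

**Step 5**
Reactants: 8 dimethyl (4aR,8aR)-5-chloro-6-formyl-4a-methyl-3,4,4a,7,8,8a-hexahydronaphthalene-1,1(2H)-dicarboxylate; 9 tributyl(ethenyl)stannane
Product: 10 dimethyl (4aR,8aS)-5-ethenyl-6-formyl-4a-methyl-3,4,4a,7,8,8a-hexahydronaphthalene-1,1(2H)-dicarboxylate
Conditions: Pd2(dba)3 (2.5 mol %), P(t-Bu)3 (10 mol %), CsF (2.2 equiv), dioxane, 80 °C
Reagents that add atoms: none
Why: Stille coupling of the beta-chloro enal, whose C–Cl bond is activated toward oxidative addition as a vinylogous acyl chloride, attaches the two-carbon unit C11–C12 to C9 without creating a stereocentre.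

**Step 6**
Reactants: 10 dimethyl (4aR,8aS)-5-ethenyl-6-formyl-4a-methyl-3,4,4a,7,8,8a-hexahydronaphthalene-1,1(2H)-dicarboxylate
Product: 11 [(4aR,8aS)-5-ethenyl-6-(hydroxymethyl)-4a-methyl-3,4,4a,7,8,8a-hexahydronaphthalene-1,1(2H)-diyl]dimethanol
Conditions: LiAlH4 (3 equiv), THF, −20 → 0 °C; then H2O, aq. NaOH
Reagents that add atoms: none
Why: Hydride reduction takes the conjugated aldehyde by 1,2-addition to the allylic alcohol and both neopentyl esters to the 1,3-diol, before any lactone is present, and creates no stereocentre.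

**Step 7**
Reactants: 11 [(4aR,8aS)-5-ethenyl-6-(hydroxymethyl)-4a-methyl-3,4,4a,7,8,8a-hexahydronaphthalene-1,1(2H)-diyl]dimethanol; 12 3-bromofuran-2(5H)-one
Product: 14 3-{2-[(4aS,8aR)-2,5,5-tris(hydroxymethyl)-8a-methyl-3,4,4a,5,6,7,8,8a-octahydronaphthalen-1-yl]ethyl}furan-2(5H)-one, via B-alkyl borane 13 (not isolated)
Conditions: 9-BBN-H (4.5 equiv), THF, 0 °C → rt; then H2O, Cs2CO3 (3 equiv), 12 (1.3 equiv), PdCl2(dppf) (5 mol %), AsPh3 (10 mol %), DMF, rt
Reagents that add atoms: none
Why: 9-BBN adds only to the terminal carbon of the monosubstituted vinyl group (the tetrasubstituted C8=C9 bond is inert, the hydroxyls are carried as borinates) and the primary B-alkyl borane undergoes B-alkyl Suzuki–Miyaura coupling with the alpha-bromo butenolide under mild aqueous base.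

**Step 8**
Reactants: 14 3-{2-[(4aS,8aR)-2,5,5-tris(hydroxymethyl)-8a-methyl-3,4,4a,5,6,7,8,8a-octahydronaphthalen-1-yl]ethyl}furan-2(5H)-one
Product: 17 3-{2-[(1R,4aS,8aS)-5,5-bis(hydroxymethyl)-8a-methyl-2-methylidenedecahydronaphthalen-1-yl]ethyl}furan-2(5H)-one, via allylic sulfonylhydrazide 15 (not isolated), via allylic diazene 16 (not isolated)
Conditions: PPh3 (2 equiv), DEAD (2 equiv), 2-nitrobenzenesulfonylhydrazide (2 equiv), THF, −30 → 23 °C
Reagents that add atoms: none
Why: Myers reductive 1,3-transposition: Mitsunobu displacement of the primary allylic C17 hydroxyl (the neopentyl hydroxyls cannot undergo SN2), loss of sulfinic acid and retro-ene loss of N2 from the diazene should deliver hydrogen to C9 on the face anti to the axial C10 methyl, setting C9–H and moving the alkene to C8=C17.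

**Step 9**
Reactants: 17 3-{2-[(1R,4aS,8aS)-5,5-bis(hydroxymethyl)-8a-methyl-2-methylidenedecahydronaphthalen-1-yl]ethyl}furan-2(5H)-one
Product: 18 3-{2-[(1S,2S,4aS,8aR)-5,5-bis(hydroxymethyl)-8a-methyloctahydro-1H-spiro[naphthalene-2,2'-oxiran]-1-yl]ethyl}furan-2(5H)-one (expected main epimer)
Conditions: dimethyldioxirane (1.1 equiv), acetone, 0 °C
Reagents that add atoms: dimethyldioxirane, CC1(C)OO1
Why: The neutral dioxirane epoxidises the electron-rich 1,1-disubstituted exocyclic alkene and leaves the electron-poor butenolide alone; attack anti to the syn-axial C10 methyl should place oxygen equatorial, and both C8 epimers converge in step 10.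

**Step 10**
Reactants: 18 3-{2-[(1S,2S,4aS,8aR)-5,5-bis(hydroxymethyl)-8a-methyloctahydro-1H-spiro[naphthalene-2,2'-oxiran]-1-yl]ethyl}furan-2(5H)-one
Product: 19 (1R,2S,4aS,8aS)-5,5-bis(hydroxymethyl)-8a-methyl-1-[2-(2-oxo-2,5-dihydrofuran-3-yl)ethyl]decahydronaphthalene-2-carbaldehyde
Conditions: BF3·OEt2 (1 equiv), CH2Cl2, −78 → −20 °C; then DBU (0.2 equiv), CH2Cl2, rt
Reagents that add atoms: none
Why: Meinwald rearrangement (Lewis-acid opening to the tertiary C8 cation and 1,2-hydride shift from C17) gives the aldehyde, and DBU equilibrates C8 to the equatorial formyl group trans to the equatorial side chain, which is the configuration of the target.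

**Compound list**
1 | 2-methylcyclohex-2-en-1-one | CC1=CCCCC1=O | starting material
2 | dimethyl malonate | COC(=O)CC(=O)OC | starting material
3 | dimethyl 2-[(1S)-2-methyl-3-oxocyclohexyl]propanedioate (both C-2 epimers) | COC(=O)C(C(=O)OC)[C@H]1CCCC(=O)C1C | intermediate
4 | dimethyl 2-[(1S,4E)-4-[(dimethylamino)methylidene]-2-methyl-3-oxocyclohexyl]propanedioate (both C-2 epimers) | COC(=O)C(C(=O)OC)[C@H]1CC/C(=C\N(C)C)C(=O)C1C | intermediate
5 | 1-chloro-3-iodopropane | ClCCCI | starting material
6 | dimethyl 2-[(1R,2R,4E)-2-(3-chloropropyl)-4-[(dimethylamino)methylidene]-2-methyl-3-oxocyclohexyl]propanedioate (present as its lithium malonate) | COC(=O)C(C(=O)OC)[C@H]1CC/C(=C\N(C)C)C(=O)[C@]1(C)CCCCl | intermediate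
7 | dimethyl (4aR,6E,8aS)-6-[(dimethylamino)methylidene]-4a-methyl-5-oxooctahydronaphthalene-1,1(2H)-dicarboxylate | C[C@@]12CCCC(C(=O)OC)(C(=O)OC)[C@H]1CC/C(=C\N(C)C)C2=O | intermediate
8 | dimethyl (4aR,8aR)-5-chloro-6-formyl-4a-methyl-3,4,4a,7,8,8a-hexahydronaphthalene-1,1(2H)-dicarboxylate | C[C@@]12CCCC(C(=O)OC)(C(=O)OC)[C@H]1CCC(C=O)=C2Cl | intermediate
9 | tributyl(ethenyl)stannane | C=C[Sn](CCCC)(CCCC)CCCC | starting material
10 | dimethyl (4aR,8aS)-5-ethenyl-6-formyl-4a-methyl-3,4,4a,7,8,8a-hexahydronaphthalene-1,1(2H)-dicarboxylate | C[C@@]12CCCC(C(=O)OC)(C(=O)OC)[C@H]1CCC(C=O)=C2C=C | intermediate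
11 | [(4aR,8aS)-5-ethenyl-6-(hydroxymethyl)-4a-methyl-3,4,4a,7,8,8a-hexahydronaphthalene-1,1(2H)-diyl]dimethanol | C[C@@]12CCCC(CO)(CO)[C@H]1CCC(CO)=C2C=C | intermediate
12 | 3-bromofuran-2(5H)-one | O=C1OCC=C1Br | starting material
13 | B-alkyl-9-BBN adduct of 11 (boron on the terminal side-chain carbon C12; the three hydroxyls as O-(9-BBN) borinates) | C[C@@]12CCCC(COB3C4CCCC3CCC4)(COB3C4CCCC3CCC4)[C@H]1CCC(COB1C3CCCC1CCC3)=C2CCB1C2CCCC1CCC2 | intermediate
14 | 3-{2-[(4aS,8aR)-2,5,5-tris(hydroxymethyl)-8a-methyl-3,4,4a,5,6,7,8,8a-octahydronaphthalen-1-yl]ethyl}furan-2(5H)-one | C[C@@]12CCCC(CO)(CO)[C@H]1CCC(CO)=C2CCC1=CCOC1=O | intermediate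
15 | N-allylic 2-nitrobenzenesulfonohydrazide of 14 (C17–N(NH2)SO2Ar in place of C17–OH) | C[C@@]12CCCC(CO)(CO)[C@H]1CCC(CN(N)S(=O)(=O)c3ccccc3[N+](=O)[O-])=C2CCC1=CCOC1=O | intermediate
16 | allylic monoalkyl diazene of 14 (C17–N=NH in place of C17–OH) | C[C@@]12CCCC(CO)(CO)[C@H]1CCC(CN=N)=C2CCC1=CCOC1=O | intermediate
17 | 3-{2-[(1R,4aS,8aS)-5,5-bis(hydroxymethyl)-8a-methyl-2-methylidenedecahydronaphthalen-1-yl]ethyl}furan-2(5H)-one | C[C@@]12CCCC(CO)(CO)[C@H]1CCC(=C)[C@H]2CCC1=CCOC1=O | intermediate
18 | 3-{2-[(1S,2S,4aS,8aR)-5,5-bis(hydroxymethyl)-8a-methyloctahydro-1H-spiro[naphthalene-2,2'-oxiran]-1-yl]ethyl}furan-2(5H)-one | C[C@@]12CCCC(CO)(CO)[C@H]1CC[C@@]3(CO3)[C@H]2CCC1=CCOC1=O | intermediate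
19 | (1R,2S,4aS,8aS)-5,5-bis(hydroxymethyl)-8a-methyl-1-[2-(2-oxo-2,5-dihydrofuran-3-yl)ethyl]decahydronaphthalene-2-carbaldehyde | C[C@@]12CCCC(CO)(CO)[C@H]1CC[C@H](C=O)[C@H]2CCC1=CCOC1=O | target

**Step count and risks**

Total step count: 10. Longest linear sequence: 10 steps (1 → 19).

Steps most likely to fail:

1. Step 3 (key step). The malonate carbon may be alkylated by the iodide before the hindered C10 enolate, after which intramolecular enolate alkylation would erode the trans ring fusion; the final ring closure onto the chloride may also stall. Fallback, from 4 back to 7, making the two bonds separately: the same dianion is quenched at C10 with allyl bromide to give dimethyl 2-[(1R,2R,4E)-4-[(dimethylamino)methylidene]-2-methyl-3-oxo-2-(prop-2-en-1-yl)cyclohexyl]propanedioate F3. Hydroboration with 9-BBN and oxidation with NaBO3·4H2O give the primary alcohol dimethyl 2-[(1R,2R,4E)-4-[(dimethylamino)methylidene]-2-(3-hydroxypropyl)-2-methyl-3-oxocyclohexyl]propanedioate F4. MsCl/Et3N gives the mesylate dimethyl 2-[(1R,2R,4E)-4-[(dimethylamino)methylidene]-2-{3-[(methanesulfonyl)oxy]propyl}-2-methyl-3-oxocyclohexyl]propanedioate F5, and NaH in THF closes ring A through the malonate anion to return to 7.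

2. Step 1. Conjugate addition to the alpha-methyl enone may be slow and the enantioselectivity may fall short. Fallback, from 2 to 4, setting the stereocentre on the unsubstituted enone: 2 adds to commercial cyclohex-2-en-1-one (O=C1C=CCCC1) under the same aluminate catalysis, a well-precedented case, to give dimethyl 2-[(1S)-3-oxocyclohexyl]propanedioate F1. Bredereck's reagent condenses at the less hindered alpha-methylene to give dimethyl 2-[(1S,4E)-4-[(dimethylamino)methylidene]-3-oxocyclohexyl]propanedioate F2. The dianion of F2 (LiN(i-Pr)2, 2.2 equiv) is methylated with MeI (1.0 equiv) at the alpha-prime carbon, which returns to 4.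

3. Step 8. The Mitsunobu activation may be diverted by the free 1,3-diol, or substitution at the hindered allylic position may be incomplete. Fallback, from 14 to 17, reaching the same diazene through a hydrazone: MnO2 oxidises only the allylic alcohol to 3-{2-[(4aS,8aR)-2-formyl-5,5-bis(hydroxymethyl)-8a-methyl-3,4,4a,5,6,7,8,8a-octahydronaphthalen-1-yl]ethyl}furan-2(5H)-one F6. TsNHNH2 gives its (E)-4-methylbenzenesulfonohydrazone F7. Catecholborane followed by NaOAc·3H2O (alkene-transposing hydrazone reduction) gives 17.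

**Further compounds**
F1 | step 1 | dimethyl 2-[(1S)-3-oxocyclohexyl]propanedioate | COC(=O)C(C(=O)OC)[C@H]1CCCC(=O)C1
F2 | step 1 | dimethyl 2-[(1S,4E)-4-[(dimethylamino)methylidene]-3-oxocyclohexyl]propanedioate | COC(=O)C(C(=O)OC)[C@H]1CC/C(=C\N(C)C)C(=O)C1
F3 | step 3 | dimethyl 2-[(1R,2R,4E)-4-[(dimethylamino)methylidene]-2-methyl-3-oxo-2-(prop-2-en-1-yl)cyclohexyl]propanedioate | COC(=O)C(C(=O)OC)[C@H]1CC/C(=C\N(C)C)C(=O)[C@]1(C)CC=C
F4 | step 3 | dimethyl 2-[(1R,2R,4E)-4-[(dimethylamino)methylidene]-2-(3-hydroxypropyl)-2-methyl-3-oxocyclohexyl]propanedioate | COC(=O)C(C(=O)OC)[C@H]1CC/C(=C\N(C)C)C(=O)[C@]1(C)CCCO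
F5 | step 3 | dimethyl 2-[(1R,2R,4E)-4-[(dimethylamino)methylidene]-2-{3-[(methanesulfonyl)oxy]propyl}-2-methyl-3-oxocyclohexyl]propanedioate | COC(=O)C(C(=O)OC)[C@H]1CC/C(=C\N(C)C)C(=O)[C@]1(C)CCCOS(C)(=O)=O
F6 | step 8 | 3-{2-[(4aS,8aR)-2-formyl-5,5-bis(hydroxymethyl)-8a-methyl-3,4,4a,5,6,7,8,8a-octahydronaphthalen-1-yl]ethyl}furan-2(5H)-one | C[C@@]12CCCC(CO)(CO)[C@H]1CCC(C=O)=C2CCC1=CCOC1=O
F7 | step 8 | (E)-4-methylbenzenesulfonohydrazone of F6 | C[C@@]12CCCC(CO)(CO)[C@H]1CCC(/C=N/NS(=O)(=O)c3ccc(C)cc3)=C2CCC1=CCOC1=O
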